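The retrosynthesis first removes the prenyl C–O bond and the masking groups. It then cuts two ring bonds of the formyl-bearing benzene ring, C(OH)–C(aroyl) and C(O-prenyl)–C(CHO), which gives a 4-methyl-2-silyloxyfuran and the ynone Ar–CO–C≡C–CH(OEt)2. Further cuts are the CO–C(sp) bond (chromene-8-carbaldehyde + 3,3-diethoxypropyne), the C8–CHO bond (aryllithium + DMF) and the pyran ring (resorcinol + 3-methylbut-2-enoic acid).
Enabling feature: the formyl-bearing ring is a 1,4-dioxygenated benzene that reads, going round, C–O-prenyl, C–CHO, C–aroyl, C–OH, C–H, C–CH3. The carbons C(O-prenyl), C(CH3), C(H) and C(OH) map onto C5, C4, C3 and C2 of a 4-methyl-2-oxyfuran, and the neighbouring CHO- and aroyl-bearing carbons map onto the two carbons of an alkyne. The ring is therefore the aromatised form of a furan–alkyne [4+2] adduct whose two oxygens are already different.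
Forward order: a dihydropyranone ring is fused to resorcinol and converted to the 2,2-dimethylchromene, C8 is formylated, and the four-carbon alkyne chain is added and oxidised to the ynone. The second benzene ring is made last by cycloaddition and bridge opening, followed by O-prenylation and unmasking.
Stereochemistry: the target has no stereocentre and no stereogenic double bond. The carbinol and bridgehead centres that appear on the way are racemic and are erased again.

Key step: step 9

Remark: the target is achiral, so the single-enantiomer requirement is met trivially. It is treated as the open hydroxy-aldehyde as drawn, which in solution may equilibrate with the seven-membered lactol formed by the chromene 7-OH and the CHO group.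

Step 1
Reactants: 1 resorcinol; 2 3-methylbut-2-enoic acid
Product: 4 7-hydroxy-2,2-dimethylchroman-4-one, via dihydroxyphenyl enone 3 (not isolated)
Conditions: P2O5, MeSO3H, 70 °C
Reagents that add atoms: none
Why: Friedel–Crafts acylation at C4 of resorcinol followed by intramolecular oxa-Michael addition of the ortho hydroxyl to the enone is the standard one-pot chromanone synthesis, and it leaves free the hydroxyl para to the acyl-bearing carbon.

Step 2
Reactants: 4 7-hydroxy-2,2-dimethylchroman-4-one
Product: 5 7-(methoxymethoxy)-2,2-dimethylchroman-4-one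
Conditions: MOMCl, iPr2NEt, CH2Cl2, 0 °C → rt
Reagents that add atoms: chloromethyl methyl ether (MOMCl), COCCl
Why: Williamson-type O-alkylation (MOM ether formation) of the only phenol, which is acidic because it is para to the ketone; MOM is chosen because it later directs the lithiation.

Step 3
Reactants: 5 7-(methoxymethoxy)-2,2-dimethylchroman-4-one
Product: 6 7-(methoxymethoxy)-2,2-dimethylchroman-4-ol (racemic)
Conditions: NaBH4, MeOH, 0 °C → rt
Reagents that add atoms: none
Why: Borohydride 1,2-reduction of an aryl ketone; the carbinol centre forms as a racemate and is removed in the next step.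

Step 4
Reactants: 6 7-(methoxymethoxy)-2,2-dimethylchroman-4-ol
Product: 8 7-(methoxymethoxy)-2,2-dimethyl-2H-chromene, via benzylic mesylate 7 (not isolated)
Conditions: MsCl, Et3N, CH2Cl2, 0 °C → rt
Reagents that add atoms: none
Why: Mesylation–elimination; the benzylic C4–O bond is activated by the para OMOM group and the ortho ring oxygen, so the mesylate should lose methanesulfonate under basic conditions that cannot harm the MOM acetal.

Step 5
Reactants: 8 7-(methoxymethoxy)-2,2-dimethyl-2H-chromene
Product: 10 7-(methoxymethoxy)-2,2-dimethyl-2H-chromene-8-carbaldehyde, via 8-lithiochromene 9 (not isolated)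
Conditions: n-BuLi, TMEDA, THF, −78 → 0 °C; DMF, −78 °C → rt; H2O
Reagents that add atoms: N,N-dimethylformamide (DMF), CN(C)C=O
Why: Directed ortho-metalation; C8–H lies between the OMOM group and the ring oxygen, whose combined coordination and inductive acidification favour it over C6–H, and trapping an aryllithium with DMF is a standard formylation.

Step 6
Reactants: 10 7-(methoxymethoxy)-2,2-dimethyl-2H-chromene-8-carbaldehyde; 11 3,3-diethoxyprop-1-yne
Product: 13 4,4-diethoxy-1-[7-(methoxymethoxy)-2,2-dimethyl-2H-chromen-8-yl]but-2-yn-1-ol (racemic), via lithium acetylide 12 (not isolated)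
Conditions: 11, n-BuLi, THF, −78 °C; then 10, −78 → 0 °C; H2O
Reagents that add atoms: none
Why: 1,2-Addition of a lithium acetylide to an aromatic aldehyde; the acetal and MOM groups are inert to base, and the racemic carbinol centre is removed in the next step.

Step 7
Reactants: 13 4,4-diethoxy-1-[7-(methoxymethoxy)-2,2-dimethyl-2H-chromen-8-yl]but-2-yn-1-ol
Product: 14 4,4-diethoxy-1-[7-(methoxymethoxy)-2,2-dimethyl-2H-chromen-8-yl]but-2-yn-1-one
Conditions: activated MnO2, CH2Cl2, rt
Reagents that add atoms: none
Why: MnO2 oxidation of an alcohol that is both benzylic and propargylic; the neutral heterogeneous conditions leave the acetal, MOM ether and chromene double bond untouched.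

Step 8
Reactants: 15 4-methylfuran-2(5H)-one
Product: 16 4-methyl-2-(triisopropylsilyloxy)furan
Conditions: TIPSOTf, Et3N, CH2Cl2, 0 °C → rt; used freshly made
Reagents that add atoms: triisopropylsilyl trifluoromethanesulfonate (TIPSOTf), CC(C)[Si](C(C)C)(C(C)C)OS(=O)(=O)C(F)(F)F
Why: Soft enolisation and O-silylation of a butenolide (silyl dienolate formation); loss of the C5 proton is driven by formation of the aromatic furan, and the TIPS derivative is robust enough to handle.

Step 9
Reactants: 14 4,4-diethoxy-1-[7-(methoxymethoxy)-2,2-dimethyl-2H-chromen-8-yl]but-2-yn-1-one; 16 4-methyl-2-(triisopropylsilyloxy)furan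
Product: 18 [2-(diethoxymethyl)-3-hydroxy-4-methyl-6-(triisopropylsilyloxy)phenyl][7-(methoxymethoxy)-2,2-dimethyl-2H-chromen-8-yl]methanone, via 7-oxanorbornadiene cycloadduct 17 (not isolated)
Conditions: 16 (2 equiv), PhMe, 80 °C, no Lewis acid; then SiO2, CH2Cl2, rt
Reagents that add atoms: none
Why: This is a normal-electron-demand Diels–Alder reaction of an electron-rich 2-silyloxyfuran with an acetylenic ketone followed by opening of the oxygen bridge, i.e. the known silyloxy-/alkoxyfuran–activated-alkyne benzannulation to 4-oxygenated phenols, applied here to a more crowded aroyl ynone. Furan C5 bonds to the acetal-bearing alkyne carbon (β to the ketone) and furan C2 to the α-carbon in a concerted, asynchronous, intermolecular [4+2] closure that forms the one new six-membered carbocycle as 17. In 17 the silyloxy bridgehead is a ketal carbon, so its C–O bridge bond ionises to a silyloxy-stabilised cyclohexadienyl cation and the other bridgehead loses its proton; the bridge oxygen thus ends as the free phenol between the methyl- and acetal-bearing carbons, and the OTIPS group ends next to the aroyl carbon. The two bridgehead stereocentres of 17 form as a racemate and vanish on aromatisation, so no stereocontrol is needed. The required regioselectivity rests on matched polarisation: the C2 silyloxy donor and the C4 methyl group both place the largest HOMO coefficient on C5, the ketone places the largest LUMO coefficient on the β-carbon, and the twisted di-ortho-substituted aryl group donates little into the carbonyl group and so leaves the alkyne activated. Ring closure rather than an open vinylogous Mukaiyama–Michael butenolide is favoured by leaving out Lewis acids, and the electron-rich chromene C3=C4 bond does not compete as a dienophile.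

Step 10
Reactants: 18 benzophenone phenol from step 9; 19 1-bromo-3-methylbut-2-ene (prenyl bromide)
Product: 20 [2-(diethoxymethyl)-4-methyl-3-(3-methylbut-2-enyloxy)-6-(triisopropylsilyloxy)phenyl][7-(methoxymethoxy)-2,2-dimethyl-2H-chromen-8-yl]methanone
Conditions: K2CO3, acetone, rt; 18 used without storage
Reagents that add atoms: none
Why: Williamson ether synthesis on the single free phenol with a reactive allylic bromide; both ortho positions are blocked against C-alkylation, and the aryl TIPS ether, acetal and MOM group tolerate K2CO3 in acetone.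

Step 11
Reactants: 20 prenyl ether from step 10
Product: 21 [2-(diethoxymethyl)-6-hydroxy-4-methyl-3-(3-methylbut-2-enyloxy)phenyl][7-(methoxymethoxy)-2,2-dimethyl-2H-chromen-8-yl]methanone
Conditions: TBAF, AcOH (1:1), THF, 0 °C
Reagents that add atoms: none
Why: Fluoride-mediated desilylation of an aryl silyl ether, fast because the released phenoxide is ortho to the ketone; the acetate buffer keeps the medium nearly neutral, so both acetals and the prenyl ether are unaffected.

Step 12
Reactants: 21 phenol from step 11
Product: 23 3-hydroxy-2-(7-hydroxy-2,2-dimethyl-2H-chromene-8-carbonyl)-5-methyl-6-(3-methylbut-2-enyloxy)benzaldehyde (target), via MOM-protected aldehyde 22 (not isolated)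
Conditions: 2 M aq HCl, THF, rt → 40 °C, stopped as soon as 22 is consumed
Reagents that add atoms: water, O
Why: Acid-catalysed acetal hydrolysis; the benzylic diethyl acetal goes first through its aryl-stabilised oxocarbenium ion, and the MOM acetal follows readily because the departing phenol is ortho to the ketone and leaves as a hydrogen-bonded good leaving group, so dilute acid and short contact should suffice and should spare the prenyl ether and the 2,2-dimethylchromene.

Compound list
1 | resorcinol | Oc1cccc(O)c1 | starting material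
2 | 3-methylbut-2-enoic acid | CC(C)=CC(=O)O | starting material
3 | 1-(2,4-dihydroxyphenyl)-3-methylbut-2-en-1-one | CC(C)=CC(=O)c1ccc(O)cc1O | intermediate
4 | 7-hydroxy-2,2-dimethylchroman-4-one | CC1(C)CC(=O)c2ccc(O)cc2O1 | intermediate
5 | 7-(methoxymethoxy)-2,2-dimethylchroman-4-one | COCOc1ccc2C(=O)CC(C)(C)Oc2c1 | intermediate
6 | 7-(methoxymethoxy)-2,2-dimethylchroman-4-ol (racemic) | COCOc1ccc2C(O)CC(C)(C)Oc2c1 | intermediate
7 | 7-(methoxymethoxy)-2,2-dimethylchroman-4-yl methanesulfonate (racemic) | COCOc1ccc2C(OS(C)(=O)=O)CC(C)(C)Oc2c1 | intermediate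
8 | 7-(methoxymethoxy)-2,2-dimethyl-2H-chromene | COCOc1ccc2C=CC(C)(C)Oc2c1 | intermediate
9 | 8-lithio-7-(methoxymethoxy)-2,2-dimethyl-2H-chromene | COCOc1ccc2C=CC(C)(C)Oc2c1[Li] | intermediate
10 | 7-(methoxymethoxy)-2,2-dimethyl-2H-chromene-8-carbaldehyde | COCOc1ccc2C=CC(C)(C)Oc2c1C=O | intermediate
11 | 3,3-diethoxyprop-1-yne | C#CC(OCC)OCC | starting material
12 | lithium 3,3-diethoxyprop-1-yn-1-ide | [Li]C#CC(OCC)OCC | intermediate
13 | 4,4-diethoxy-1-[7-(methoxymethoxy)-2,2-dimethyl-2H-chromen-8-yl]but-2-yn-1-ol (racemic) | CCOC(OCC)C#CC(O)c1c(OCOC)ccc2C=CC(C)(C)Oc12 | intermediate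
14 | 4,4-diethoxy-1-[7-(methoxymethoxy)-2,2-dimethyl-2H-chromen-8-yl]but-2-yn-1-one | CCOC(OCC)C#CC(=O)c1c(OCOC)ccc2C=CC(C)(C)Oc12 | intermediate
15 | 4-methylfuran-2(5H)-one | CC1=CC(=O)OC1 | starting material
16 | 4-methyl-2-(triisopropylsilyloxy)furan | Cc1coc(O[Si](C(C)C)(C(C)C)C(C)C)c1 | intermediate
17 | [3-(diethoxymethyl)-5-methyl-1-(triisopropylsilyloxy)-7-oxabicyclo[2.2.1]hepta-2,5-dien-2-yl][7-(methoxymethoxy)-2,2-dimethyl-2H-chromen-8-yl]methanone (racemic) | CCOC(OCC)C1=C(C(=O)c3c(OCOC)ccc4C=CC(C)(C)Oc34)C2(O[Si](C(C)C)(C(C)C)C(C)C)C=C(C)C1O2 | intermediate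
18 | [2-(diethoxymethyl)-3-hydroxy-4-methyl-6-(triisopropylsilyloxy)phenyl][7-(methoxymethoxy)-2,2-dimethyl-2H-chromen-8-yl]methanone | CCOC(OCC)c1c(O)c(C)cc(O[Si](C(C)C)(C(C)C)C(C)C)c1C(=O)c1c(OCOC)ccc2C=CC(C)(C)Oc12 | intermediate
19 | 1-bromo-3-methylbut-2-ene (prenyl bromide) | CC(C)=CCBr | starting material
20 | [2-(diethoxymethyl)-4-methyl-3-(3-methylbut-2-enyloxy)-6-(triisopropylsilyloxy)phenyl][7-(methoxymethoxy)-2,2-dimethyl-2H-chromen-8-yl]methanone | CCOC(OCC)c1c(OCC=C(C)C)c(C)cc(O[Si](C(C)C)(C(C)C)C(C)C)c1C(=O)c1c(OCOC)ccc2C=CC(C)(C)Oc12 | intermediate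
21 | [2-(diethoxymethyl)-6-hydroxy-4-methyl-3-(3-methylbut-2-enyloxy)phenyl][7-(methoxymethoxy)-2,2-dimethyl-2H-chromen-8-yl]methanone | CCOC(OCC)c1c(OCC=C(C)C)c(C)cc(O)c1C(=O)c1c(OCOC)ccc2C=CC(C)(C)Oc12 | intermediate
22 | 3-hydroxy-2-[7-(methoxymethoxy)-2,2-dimethyl-2H-chromene-8-carbonyl]-5-methyl-6-(3-methylbut-2-enyloxy)benzaldehyde | CC(C)=CCOc1c(C)cc(O)c(C(=O)c2c(OCOC)ccc3c2OC(C)(C)C=C3)c1C=O | intermediate
23 | 3-hydroxy-2-(7-hydroxy-2,2-dimethyl-2H-chromene-8-carbonyl)-5-methyl-6-(3-methylbut-2-enyloxy)benzaldehyde (CNP0150093.0) | CC(C)=CCOc1c(C)cc(O)c(C(=O)c2c(O)ccc3c2OC(C)(C)C=C3)c1C=O | target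

Total step count: 12. Longest linear sequence: 11 (steps 1–7 and 9–12). Step 8 is a one-step side branch.

Steps most likely to fail

Step 9. Both new bonds form at crowded carbons, since the α-carbon sits beside a di-ortho-substituted aroyl group, so the cycloaddition may stall. The furan may also add in an open vinylogous Michael sense without closing the ring, or it may be desilylated on long heating. The fallback builds the ring on a small dienophile and attaches the chromene afterwards. It sets out from 11 and 16 and comes back at 20.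
- The acetylide 12 made from 11 is formylated with DMF to 4,4-diethoxybut-2-ynal F1.
- F1 should react with 16 through the oxa-bridged cycloadduct F2 to give 2-(diethoxymethyl)-3-hydroxy-4-methyl-6-(triisopropylsilyloxy)benzaldehyde F3.
- Alkylation of F3 with 19 (K2CO3, acetone) gives the prenyl ether aldehyde F4.
- Addition of the aryllithium 9 (from 8) to F4 gives the diaryl carbinol F5.
- MnO2 oxidation of F5 gives 20.

Step 12. The prenyl ether may be lost by acid-induced ionisation to the prenyl cation, or the chromene may be attacked by acid, before the MOM acetal is fully cleaved. The fallback removes the MOM group before the prenyl ether exists. It sets out from 18 and comes back at 23.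
- 18 is treated with catalytic HCl in dry ethanol, in which the diethyl acetal merely exchanges with the solvent, to give the MOM-free diphenol F6.
- The chromene hydroxyl of F6 is held in a hydrogen bond to the ketone, so one equivalent of 19 with K2CO3 in acetone should alkylate only the non-chelated hydroxyl, giving the chelated-phenol prenyl ether F7.
- TBAF/AcOH then gives the bis-phenol acetal F8.
- PPTS in wet acetone, far milder than what a MOM ether requires, hydrolyses the acetal of F8 to 23.

Step 5. Site selectivity may be poor (metalation at C6 instead of C8), or metalation may be incomplete because the ring oxygen flanked by the gem-dimethyl carbon coordinates lithium weakly. The fallback places the formyl group on the symmetric resorcinol stage, where only one doubly activated site exists, and closes the pyran ring afterwards. It sets out from 1 and comes back at 10.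
- 1 is converted (MOMCl, iPr2NEt) to 1,3-bis(methoxymethoxy)benzene F9.
- Lithiation of F9 between the two OMOM groups and a DMF quench give 2,6-bis(methoxymethoxy)benzaldehyde F10.
- Brief dilute acid removes one MOM group to give 2-hydroxy-6-(methoxymethoxy)benzaldehyde F11; the second cleavage is slower once the free OH is hydrogen-bonded to the aldehyde.
- O-alkylation of F11 with 3-chloro-3-methylbut-1-yne (K2CO3, KI, cat. CuI, DMF) gives the 1,1-dimethylpropargyl ether F12.
- Heating F12 in N,N-diethylaniline (aromatic propargyl Claisen rearrangement, 1,5-H shift, oxa-6π electrocyclisation at the only free ortho carbon) gives 10.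

Further compounds
F1 | step 9 | 4,4-diethoxybut-2-ynal | CCOC(OCC)C#CC=O
F2 | step 9 | 3-(diethoxymethyl)-5-methyl-1-(triisopropylsilyloxy)-7-oxabicyclo[2.2.1]hepta-2,5-diene-2-carbaldehyde (racemic) | CCOC(OCC)C1=C(C=O)C2(O[Si](C(C)C)(C(C)C)C(C)C)C=C(C)C1O2
F3 | step 9 | 2-(diethoxymethyl)-3-hydroxy-4-methyl-6-(triisopropylsilyloxy)benzaldehyde | CCOC(OCC)c1c(O)c(C)cc(O[Si](C(C)C)(C(C)C)C(C)C)c1C=O
F4 | step 9 | 2-(diethoxymethyl)-4-methyl-3-(3-methylbut-2-enyloxy)-6-(triisopropylsilyloxy)benzaldehyde | CCOC(OCC)c1c(OCC=C(C)C)c(C)cc(O[Si](C(C)C)(C(C)C)C(C)C)c1C=O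
F5 | step 9 | [2-(diethoxymethyl)-4-methyl-3-(3-methylbut-2-enyloxy)-6-(triisopropylsilyloxy)phenyl][7-(methoxymethoxy)-2,2-dimethyl-2H-chromen-8-yl]methanol (racemic) | CCOC(OCC)c1c(OCC=C(C)C)c(C)cc(O[Si](C(C)C)(C(C)C)C(C)C)c1C(O)c1c(OCOC)ccc2C=CC(C)(C)Oc12
F6 | step 12 | [2-(diethoxymethyl)-3-hydroxy-4-methyl-6-(triisopropylsilyloxy)phenyl](7-hydroxy-2,2-dimethyl-2H-chromen-8-yl)methanone | CCOC(OCC)c1c(O)c(C)cc(O[Si](C(C)C)(C(C)C)C(C)C)c1C(=O)c1c(O)ccc2C=CC(C)(C)Oc12
F7 | step 12 | [2-(diethoxymethyl)-4-methyl-3-(3-methylbut-2-enyloxy)-6-(triisopropylsilyloxy)phenyl](7-hydroxy-2,2-dimethyl-2H-chromen-8-yl)methanone | CCOC(OCC)c1c(OCC=C(C)C)c(C)cc(O[Si](C(C)C)(C(C)C)C(C)C)c1C(=O)c1c(O)ccc2C=CC(C)(C)Oc12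
F8 | step 12 | [2-(diethoxymethyl)-6-hydroxy-4-methyl-3-(3-methylbut-2-enyloxy)phenyl](7-hydroxy-2,2-dimethyl-2H-chromen-8-yl)methanone | CCOC(OCC)c1c(OCC=C(C)C)c(C)cc(O)c1C(=O)c1c(O)ccc2C=CC(C)(C)Oc12
F9 | step 5 | 1,3-bis(methoxymethoxy)benzene | COCOc1cccc(OCOC)c1
F10 | step 5 | 2,6-bis(methoxymethoxy)benzaldehyde | COCOc1cccc(OCOC)c1C=O
F11 | step 5 | 2-hydroxy-6-(methoxymethoxy)benzaldehyde | COCOc1cccc(O)c1C=O
F12 | step 5 | 2-(methoxymethoxy)-6-(2-methylbut-3-yn-2-yloxy)benzaldehyde | C#CC(C)(C)Oc1cccc(OCOC)c1C=O
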